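**Assumption (remark on the chemistry):** the target is treated as the freely equilibrating enol/tricarbonyl tautomer set of the given SMILES. CIP analysis of that SMILES gives C5 = S in the ring and C14' = S in the side chain, and the route is built for these descriptors.

## Analysis of the target

The target is a 3-acyltetronic acid. Its furan-2(5H)-one ring (O1–C2(=O)–C3=C4(OH)–C5) carries a hydroxymethyl group on the sp3 carbon C5 and, on C3, a 14-methylhexadecanoyl chain (C1'–C16', methyl branch on C14'). There are two stereocentres, C5 (S) and C14' (S). They lie sixteen bonds apart and cannot influence each other, so each needs its own source of chirality, and the remote anteiso centre can hardly be corrected late.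

Ring carbon C3 is a triacylmethane carbon, bonded to the lactone carbonyl C2, the enol carbon C4 and the ketone C1'. This array is strongly acidic, chelates metals, is awkward to purify and loses an acyl group to nucleophiles. C5–H sits next to the carbonyl-level carbon C4 and has a β-hydroxyl, so strong base threatens epimerisation and elimination across C5–CH2OH.

The hard points are three:
- the C3–C1' bond, where C-acylation competes with O-acylation;
- telling apart the two oxygens that become O1 and the CH2OH oxygen, so that a five- and not a six-membered lactone closes;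
- keeping the free tricarbonyl out of as many steps as possible.

The feature the route exploits is the array O–C4–C3–C1'(=O) of ring carbons C4 and C3 and side-chain carbon C1'. It has the oxidation pattern of C5–C4–C3 of a 1,2-oxazole (isoxazole), with C2 as its 4-carboxylate and a nitrogen standing in for the C1' oxygen.

## Retrosynthetic reasoning

**16 to 13.** The lactone bond O1–C2 is opened and the C1' carbonyl oxygen is exchanged for an amino group. This leads back through 15 and 14 to the open-chain enaminone ester 13, in which O1 and the hydroxymethyl oxygen are still tied together in the acetonide that the starting material brings along. The cut is made here because it postpones the free tricarbonyl to the last operation. One acidic medium has to cleave the ketal, close the secondary hydroxyl onto the ester (five-membered ring) and hydrolyse the enamine.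

**13 to 12.** The enamine nitrogen and the C4 ketone oxygen are reconnected by an N–O bond, which gives the aromatic isoxazole 12. This turns the acidic, chelating triacylmethane into a neutral, base-tolerant heteroarene that can be purified normally. The forward reaction only has to break the weakest bond of the ring by hydrogenolysis.

**12 to 7 and 9 (key disconnection).** The isoxazole is cut at C3–C4 (the future C1'–C3 bond) and at O1–C5 (the future O–C4 bond). The fragments are the nitrile oxide 10, generated from hydroximoyl chloride 7, and the enolate of β-ketoester 9. This cut separates the lipid chain from the chiral head group exactly at the acyl carbon. It also makes the C- versus O-acylation problem vanish by construction, because the dipole can only deliver carbon to carbon and oxygen to the ketone carbon. The forward reaction must capture a short-lived aliphatic nitrile oxide and close and aromatise the ring without touching the γ-stereocentre of 9.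

**9 to 8.** The C2–C3 bond of 9 is cut, which is a crossed Claisen condensation of a two-carbon ester enolate with the glycerate ester 8. The acetonide of 8 is kept: it protects both oxygens until the last step, so no protecting-group step is spent on the head group.

**7 to 6 to 5 to 4.** These are functional-group changes at C1' only: chlorination of oxime 6, oximation of aldehyde 5, oxidation of alcohol 4. They leave the carbon skeleton untouched.

**4 to 3 and 2, 3 from 1.** The chain is cut at C12'–C13', between the unbranched C12 segment 2 and the (S)-2-methylbutyl unit of 1. The C14' stereocentre is bought with 1. It is β to the reacting carbon of Grignard reagent 3, so a copper-catalysed sp3–sp3 coupling cannot scramble it.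

## Alternatives that were turned down

**Alternative 1:** the textbook Lacey–Dieckmann route.
- Disconnection: the lactone ester bond O1–C2 is made first between two molecules, and the ring is closed at C3–C4.
- Forward key step: thermolysis of the acylated 2,2-dimethyl-1,3-dioxane-4,6-dione A1 (the acyl Meldrum's acid of the C17 chain, two steps from 4) in the presence of the mono-protected glycerate A2 transfers the β-ketoacyl group to the hydroxyl of A2 and gives diester A3. Strong base then closes C3–C4 by Dieckmann condensation to trityl ether A4, and acid removes the trityl group.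
- Why turned down: it is the route drawn first. The two hydroxyls of the glycerate must be told apart beforehand (two extra steps from 8 to A2) and unmasked afterwards. The Dieckmann step puts strong base on A3, whose glycerate α-hydrogen is flanked by an ester and an acyloxy group and has a β-trityloxy group, so epimerisation and β-elimination compete with ring closure. The free tricarbonyl A4 must then survive purification and a deprotection. The step count is no lower than the route chosen.

**Alternative 2:** acyl transfer onto a finished ring.
- Disconnection: C3–C1' alone, on the preformed tetronic acid A5.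
- Forward key step: carbodiimide coupling of A5 with the acid A6 gives enol ester A7. A nucleophilic pyridine catalyst then moves the acyl group from O4 to C3 (Fries-type 1,3-shift) to give A4.
- Why turned down: the key step only decorates. The ring A5 has to be made first from A2 by a Claisen/lactonisation sequence, three to four steps from 8. The O-to-C shift runs through an acylpyridinium/tetronate ion pair, which for a long enolisable acyl group can also collapse by deacylation. The sequence again ends with the protected free tricarbonyl A4.

**Alternative 3:** the same dipole on a ring-first precursor.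
- Disconnection: C3–C1' and O–C4, both made on an intact lactone.
- Forward key step: (3+2) cycloaddition of 10 to the chiral butenolide A8, anti to its C5 substituent, gives the cis-fused dihydroisoxazole A9.
- Why turned down: in A9 the future C4 is only at the alcohol level. A further dehydrogenation to the strained aromatic bicycle A10 is needed, with no leaving group to drive it. Regiochemistry on the enoate rests on orbital coefficients alone, not on enolate polarity, so some of the wrong regioisomer is expected. A8 belongs to the enantiomeric series of the common chiral-pool butenolide and would itself cost several steps from 8, plus a silylation and a desilylation.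

Key step: step 5

## Route

**Step 1**
Reactants: 1 (S)-1-bromo-2-methylbutane; 2 12-bromododecan-1-ol
Product: 4 (14S)-14-methylhexadecan-1-ol, via Grignard reagent 3 (not isolated)
Conditions: Mg, THF, 40 °C (1 to 3); 2 + MeMgBr (1.0 equiv), THF, −20 °C; then 3 (1.3 equiv), Li2CuCl4 (3 mol%), THF/NMP, −20 °C to rt; aq. NH4Cl
Reagents that add atoms: none
Why: Copper-catalysed cross-coupling of a primary alkylmagnesium bromide with a primary alkyl bromide; the hydroxyl of 2 is masked in the flask as its bromomagnesium alkoxide by one equivalent of MeMgBr. The stereocentre of 1 is β to the carbon–magnesium bond and is not touched, so 4 should inherit the (S) configuration unchanged.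

**Step 2**
Reactants: 4 (14S)-14-methylhexadecan-1-ol
Product: 6 (14S)-14-methylhexadecanal oxime (E/Z mixture), via aldehyde 5 (not isolated)
Conditions: TEMPO (10 mol%), PhI(OAc)2 (1.05 equiv), CH2Cl2, rt; then NH2OH·HCl (1.5 equiv), NaOAc, EtOH, rt
Reagents that add atoms: hydroxylamine hydrochloride, Cl.NO
Why: Oxoammonium (TEMPO) oxidation stops at the aldehyde 5 in the absence of water, and condensation with hydroxylamine in the same flask avoids handling a fatty aldehyde; excess hydroxylamine also destroys residual oxidant. Oxime geometry is irrelevant for the next step.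

**Step 3**
Reactants: 6 (14S)-14-methylhexadecanal oxime
Product: 7 (1Z,14S)-N-hydroxy-14-methylhexadecanimidoyl chloride
Conditions: NCS (1.05 equiv), DMF, 0 °C to rt; aqueous work-up, used crude
Reagents that add atoms: N-chlorosuccinimide, O=C1CCC(=O)N1Cl
Why: Electrophilic chlorination of an aldoxime at carbon gives the hydroximoyl chloride, the standard storable precursor of a nitrile oxide; no other site of 6 should react with NCS at room temperature.

**Step 4**
Reactants: 8 methyl (4S)-2,2-dimethyl-1,3-dioxolane-4-carboxylate
Product: 9 methyl 3-[(4S)-2,2-dimethyl-1,3-dioxolan-4-yl]-3-oxopropanoate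
Conditions: MeOAc (2.3 equiv), LiN(SiMe3)2 (2.2 equiv), THF, −78 °C; then 8, −78 °C; AcOH quench
Reagents that add atoms: methyl acetate, COC(C)=O
Why: Crossed Claisen condensation: the lithium enolate of methyl acetate adds to the activated α-alkoxy ester at −78 °C, and the product is at once deprotonated at C2 by the second equivalent of enolate. This blocks a second addition and keeps the α-alkoxy stereocentre from enolising, so the (4S) centre of 8 should be carried over unchanged.

**Step 5**
Reactants: 7 (1Z,14S)-N-hydroxy-14-methylhexadecanimidoyl chloride; 9 methyl 3-[(4S)-2,2-dimethyl-1,3-dioxolan-4-yl]-3-oxopropanoate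
Product: 12 methyl 5-[(4S)-2,2-dimethyl-1,3-dioxolan-4-yl]-3-[(13S)-13-methylpentadecyl]-1,2-oxazole-4-carboxylate, via nitrile oxide 10 (not isolated), via 5-hydroxy-4,5-dihydroisoxazole 11 (not isolated)
Conditions: 9 (1.2 equiv), NaOMe (1.2 equiv), MeOH/THF, 0 °C; 7 in THF added over 2 h; then rt
Reagents that add atoms: none
Why: The sodium enolate of 9 dehydrochlorinates 7 to nitrile oxide 10, whose electrophilic carbon is captured by the nucleophilic C2 of the enolate; the oximate oxygen then adds to the adjacent ketone carbonyl (5-exo-trig) to give 11, and loss of water across C4–C5 aromatises it to 12. Overall this is the (3+2) cyclocondensation of a nitrile oxide with a β-ketoester enolate, the classical regiospecific entry to 3,5-disubstituted isoxazole-4-carboxylates. The step forms the bond that becomes C3–C1' of the target and installs, as the ring oxygen, the atom that becomes the C4 oxygen, so the whole triacylmethane is assembled in masked, non-acidic form. No stereocentre is created, because the two sp3 ring carbons of 11 vanish on aromatisation. Regiochemistry follows from enolate polarity: carbon bonds to carbon, and oxygen closes on the ketone, which is the enolised and more electrophilic carbonyl, not on the ester. The dioxolane stereocentre is γ to the ester and should stay intact, since one equivalent of methoxide forms only the C2 monoanion. The selectivity that must be secured is capture of 10 before it dimerises; slow addition of 7 to an excess of enolate keeps 10 at low concentration.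

**Step 6**
Reactants: 12 methyl 5-[(4S)-2,2-dimethyl-1,3-dioxolan-4-yl]-3-[(13S)-13-methylpentadecyl]-1,2-oxazole-4-carboxylate
Product: 13 methyl (2E,16S)-3-amino-2-{[(4S)-2,2-dimethyl-1,3-dioxolan-4-yl]carbonyl}-16-methyloctadec-2-enoate
Conditions: H2 (1 atm), Pd/C (10 wt%), MeOH/EtOAc, rt
Reagents that add atoms: none
Why: Hydrogenolysis of the weak N–O bond (reductive ring opening of an isoxazole to a β-enaminoketone) dearomatises the ring: the ring oxygen becomes the C4 ketone oxygen and nitrogen stays on C1' as a primary enamine stabilised by two carbonyl groups. Ester, ketal and both stereocentres are inert to H2 and Pd/C; the push–pull double bond of 13 is configurationally labile, which is of no consequence.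

**Step 7**
Reactants: 13 methyl (2E,16S)-3-amino-2-{[(4S)-2,2-dimethyl-1,3-dioxolan-4-yl]carbonyl}-16-methyloctadec-2-enoate
Product: 16 (5S)-4-hydroxy-5-(hydroxymethyl)-3-[(14S)-14-methylhexadecanoyl]furan-2(5H)-one, via diol 14 (not isolated), via aminoalkylidene lactone 15 (not isolated)
Conditions: 2 M aq. HCl/THF (1:3), rt, then 55 °C
Reagents that add atoms: water, O
Why: Aqueous acid hydrolyses the ketal to diol 14; the secondary hydroxyl then closes onto the methyl ester (5-exo-trig lactonisation) to 15, the five-membered vinylogous acid being the expected ring as in the lactonisation of pentonic and 2-oxohexonic acids. Acid hydrolysis of the enamine then releases the C1' ketone. No base is present, so C5 is not deprotonated and should keep its (S) configuration.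

## Compound list

1 | (S)-1-bromo-2-methylbutane | CC[C@H](C)CBr | starting material
2 | 12-bromododecan-1-ol | OCCCCCCCCCCCCBr | starting material
3 | [(2S)-2-methylbutyl]magnesium bromide | CC[C@H](C)C[Mg]Br | intermediate
4 | (14S)-14-methylhexadecan-1-ol | CC[C@H](C)CCCCCCCCCCCCCO | intermediate
5 | (14S)-14-methylhexadecanal | CC[C@H](C)CCCCCCCCCCCCC=O | intermediate
6 | (14S)-14-methylhexadecanal oxime (E/Z mixture) | CC[C@H](C)CCCCCCCCCCCCC=NO | intermediate
7 | (1Z,14S)-N-hydroxy-14-methylhexadecanimidoyl chloride | CC[C@H](C)CCCCCCCCCCCC/C(Cl)=N/O | intermediate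
8 | methyl (4S)-2,2-dimethyl-1,3-dioxolane-4-carboxylate | COC(=O)[C@@H]1COC(C)(C)O1 | starting material
9 | methyl 3-[(4S)-2,2-dimethyl-1,3-dioxolan-4-yl]-3-oxopropanoate | COC(=O)CC(=O)[C@@H]1COC(C)(C)O1 | intermediate
10 | (14S)-14-methylhexadecanenitrile oxide | CC[C@H](C)CCCCCCCCCCCCC#[N+][O-] | intermediate
11 | methyl 5-[(4S)-2,2-dimethyl-1,3-dioxolan-4-yl]-5-hydroxy-3-[(13S)-13-methylpentadecyl]-4,5-dihydro-1,2-oxazole-4-carboxylate (mixture at C4 and C5 of the new ring) | COC(=O)C1C(CCCCCCCCCCCC[C@@H](C)CC)=NOC1(O)[C@@H]1COC(C)(C)O1 | intermediate
12 | methyl 5-[(4S)-2,2-dimethyl-1,3-dioxolan-4-yl]-3-[(13S)-13-methylpentadecyl]-1,2-oxazole-4-carboxylate | COC(=O)c1c(CCCCCCCCCCCC[C@@H](C)CC)noc1[C@@H]1COC(C)(C)O1 | intermediate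
13 | methyl (2E,16S)-3-amino-2-{[(4S)-2,2-dimethyl-1,3-dioxolan-4-yl]carbonyl}-16-methyloctadec-2-enoate | COC(=O)/C(=C(/N)CCCCCCCCCCCC[C@@H](C)CC)C(=O)[C@@H]1COC(C)(C)O1 | intermediate
14 | methyl (2E,16S)-3-amino-2-[(2S)-2,3-dihydroxypropanoyl]-16-methyloctadec-2-enoate | COC(=O)/C(=C(/N)CCCCCCCCCCCC[C@@H](C)CC)C(=O)[C@@H](O)CO | intermediate
15 | (5S)-3-[(14S)-1-amino-14-methylhexadecylidene]-5-(hydroxymethyl)furan-2,4(3H,5H)-dione | NC(CCCCCCCCCCCC[C@@H](C)CC)=C1C(=O)O[C@@H](CO)C1=O | intermediate
16 | (5S)-4-hydroxy-5-(hydroxymethyl)-3-[(14S)-14-methylhexadecanoyl]furan-2(5H)-one | CC[C@H](C)CCCCCCCCCCCCC(=O)C1=C(O)[C@H](CO)OC1=O | target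

## Step count and least certain steps

Total: 7 steps. Longest linear sequence: 6 steps (steps 1, 2, 3, 5, 6, 7); step 4 is the one-step side branch.

**Step 5 (key step).**
- What may go wrong: dimerisation of the aliphatic nitrile oxide may outrun its capture by the enolate; the oximate may close onto the ester instead of the ketone carbonyl; methoxide may solvolyse the hydroximoyl chloride.
- Fallback (sets out from 4 and 9, returns at 16): the C3–C1' bond is made by acylation instead of cycloaddition. Alcohol 4 is oxidised (TEMPO, NaOCl, then NaClO2) to (14S)-14-methylhexadecanoic acid F1, and oxalyl chloride converts this into (14S)-14-methylhexadecanoyl chloride F2. C-acylation of the MgCl2/pyridine chelate of 9 with F2 should give methyl (16S)-2-{[(4S)-2,2-dimethyl-1,3-dioxolan-4-yl]carbonyl}-16-methyl-3-oxooctadecanoate F3. The aqueous acid of step 7 (ketal hydrolysis, lactonisation) then takes F3 directly to 16, bypassing 12 to 15.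

**Step 7.**
- What may go wrong: ring closure may go through the primary instead of the secondary hydroxyl (six-membered lactone); hydrolysis of the doubly stabilised enamine may be slow; prolonged heating in acid may cause loss of water across C5–CH2OH.
- Fallback (sets out from 12, returns at 16): ring size is fixed by protection before the ring is opened. The ketal of 12 is cleaved with 80% aqueous AcOH to methyl 5-[(1S)-1,2-dihydroxyethyl]-3-[(13S)-13-methylpentadecyl]-1,2-oxazole-4-carboxylate F4. The primary hydroxyl is silylated (tert-butyldimethylsilyl chloride, imidazole) to give methyl 5-[(1S)-2-{[tert-butyl(dimethyl)silyl]oxy}-1-hydroxyethyl]-3-[(13S)-13-methylpentadecyl]-1,2-oxazole-4-carboxylate F5. Hydrogenolysis as in step 6 gives methyl (2E,16S)-3-amino-2-[(2S)-3-{[tert-butyl(dimethyl)silyl]oxy}-2-hydroxypropanoyl]-16-methyloctadec-2-enoate F6. Its only free hydroxyl closes (catalytic TsOH, toluene) to (5S)-3-[(14S)-1-amino-14-methylhexadecylidene]-5-({[tert-butyl(dimethyl)silyl]oxy}methyl)furan-2,4(3H,5H)-dione F7. Aqueous HCl/THF then hydrolyses the enamine and removes the silyl ether to give 16.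

**Step 4.**
- What may go wrong: self-condensation of the acetate enolate on warming; enolisation of 8 at the α-alkoxy carbon, with erosion of optical purity or β-elimination of the ring oxygen.
- Fallback (sets out from 8, returns at 9): a decarboxylative Claisen condensation under nearly neutral conditions. Saponification of 8 (LiOH, then careful acidification) gives (4S)-2,2-dimethyl-1,3-dioxolane-4-carboxylic acid F8. 1,1'-Carbonyldiimidazole converts it into [(4S)-2,2-dimethyl-1,3-dioxolan-4-yl](1H-imidazol-1-yl)methanone F9. Reaction of F9 with Mg(O2CCH2CO2Me)2 in THF should give 9 after loss of carbon dioxide.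

## Further compounds

F1 | step 5 | (14S)-14-methylhexadecanoic acid | CC[C@H](C)CCCCCCCCCCCCC(=O)O
F2 | step 5 | (14S)-14-methylhexadecanoyl chloride | CC[C@H](C)CCCCCCCCCCCCC(=O)Cl
F3 | step 5 | methyl (16S)-2-{[(4S)-2,2-dimethyl-1,3-dioxolan-4-yl]carbonyl}-16-methyl-3-oxooctadecanoate | COC(=O)C(C(=O)CCCCCCCCCCCC[C@@H](C)CC)C(=O)[C@@H]1COC(C)(C)O1
F4 | step 7 | methyl 5-[(1S)-1,2-dihydroxyethyl]-3-[(13S)-13-methylpentadecyl]-1,2-oxazole-4-carboxylate | COC(=O)c1c(CCCCCCCCCCCC[C@@H](C)CC)noc1[C@@H](O)CO
F5 | step 7 | methyl 5-[(1S)-2-{[tert-butyl(dimethyl)silyl]oxy}-1-hydroxyethyl]-3-[(13S)-13-methylpentadecyl]-1,2-oxazole-4-carboxylate | COC(=O)c1c(CCCCCCCCCCCC[C@@H](C)CC)noc1[C@@H](O)CO[Si](C)(C)C(C)(C)C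
F6 | step 7 | methyl (2E,16S)-3-amino-2-[(2S)-3-{[tert-butyl(dimethyl)silyl]oxy}-2-hydroxypropanoyl]-16-methyloctadec-2-enoate | COC(=O)/C(=C(/N)CCCCCCCCCCCC[C@@H](C)CC)C(=O)[C@@H](O)CO[Si](C)(C)C(C)(C)C
F7 | step 7 | (5S)-3-[(14S)-1-amino-14-methylhexadecylidene]-5-({[tert-butyl(dimethyl)silyl]oxy}methyl)furan-2,4(3H,5H)-dione | NC(CCCCCCCCCCCC[C@@H](C)CC)=C1C(=O)O[C@@H](CO[Si](C)(C)C(C)(C)C)C1=O
F8 | step 4 | (4S)-2,2-dimethyl-1,3-dioxolane-4-carboxylic acid | OC(=O)[C@@H]1COC(C)(C)O1
F9 | step 4 | [(4S)-2,2-dimethyl-1,3-dioxolan-4-yl](1H-imidazol-1-yl)methanone | O=C([C@@H]1COC(C)(C)O1)n1ccnc1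
A1 | alternative 1 | 5-[(14S)-1-hydroxy-14-methylhexadecylidene]-2,2-dimethyl-1,3-dioxane-4,6-dione | CC[C@H](C)CCCCCCCCCCCCC(O)=C1C(=O)OC(C)(C)OC1=O
A2 | alternative 1 | methyl (2S)-2-hydroxy-3-(trityloxy)propanoate | COC(=O)[C@@H](O)COC(c1ccccc1)(c1ccccc1)c1ccccc1
A3 | alternative 1 | methyl (2S)-2-{[(16S)-16-methyl-3-oxooctadecanoyl]oxy}-3-(trityloxy)propanoate | CC[C@H](C)CCCCCCCCCCCCC(=O)CC(=O)O[C@@H](COC(c1ccccc1)(c1ccccc1)c1ccccc1)C(=O)OC
A4 | alternative 1 | (5S)-4-hydroxy-3-[(14S)-14-methylhexadecanoyl]-5-[(trityloxy)methyl]furan-2(5H)-one | CC[C@H](C)CCCCCCCCCCCCC(=O)C1=C(O)[C@H](COC(c2ccccc2)(c2ccccc2)c2ccccc2)OC1=O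
A5 | alternative 2 | (5S)-4-hydroxy-5-[(trityloxy)methyl]furan-2(5H)-one | OC1=CC(=O)O[C@H]1COC(c1ccccc1)(c1ccccc1)c1ccccc1
A6 | alternative 2 | (14S)-14-methylhexadecanoic acid | CC[C@H](C)CCCCCCCCCCCCC(=O)O
A7 | alternative 2 | (2S)-5-oxo-2-[(trityloxy)methyl]-2,5-dihydrofuran-3-yl (14S)-14-methylhexadecanoate | CC[C@H](C)CCCCCCCCCCCCC(=O)OC1=CC(=O)O[C@H]1COC(c1ccccc1)(c1ccccc1)c1ccccc1
A8 | alternative 3 | (5R)-5-({[tert-butyl(dimethyl)silyl]oxy}methyl)furan-2(5H)-one | O=C1C=C[C@H](CO[Si](C)(C)C(C)(C)C)O1
A9 | alternative 3 | (6S)-6-({[tert-butyl(dimethyl)silyl]oxy}methyl)-3-[(13S)-13-methylpentadecyl]-3a,6a-dihydrofuro[3,4-d][1,2]oxazol-4(6H)-one (cis-fused, new ring oxygen anti to the C6 substituent) | O=C1O[C@@H](CO[Si](C)(C)C(C)(C)C)[C@@H]2ON=C(CCCCCCCCCCCC[C@@H](C)CC)[C@H]12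
A10 | alternative 3 | (6S)-6-({[tert-butyl(dimethyl)silyl]oxy}methyl)-3-[(13S)-13-methylpentadecyl]furo[3,4-d][1,2]oxazol-4(6H)-one | O=C1O[C@@H](CO[Si](C)(C)C(C)(C)C)c2onc(CCCCCCCCCCCC[C@@H](C)CC)c12
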